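**Plan**

1. Locants: cyclohexene C1' (alkene carbon carrying the CH2CH2 linker), C2' (alkene carbon carrying CH3), C3', C4' (CH2), C5' (CHOH), C6' (quaternary C); the bicycle is numbered as a 1-benzoxepine (O1, C2–C5, C5a, C6–C9, C9a).
2. Cuts: linker CH2–C1' (B-alkyl Suzuki–Miyaura coupling); excision of C2' (CH–CH3) from between C1' and C3' (retro one-carbon ring expansion to a cyclopentanone); side-chain CH=CH (cross-metathesis); O1–C2 and C5a–C6 (epoxide cascade); C7–CH3 (methyl addition).
3. Forward, left half: geranyl bromide → Weinreb amide → bis-epoxide → allyl ketone → silyl dienol ether → oxepane and cyclohexanone closed in one flask → tertiary carbinol.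
4. Forward, right half: 2-allyl-2-methylcyclopentane-1,3-dione → desymmetrising reduction → cyclopentanone enlarged to the cyclohexanone → enol triflate → side chain by metathesis; then union of the halves and desilylation.
5. Enabling feature: the ring carbonyl that becomes C1' lies between the fully substituted C6' and a CH2 (future C3'). Only the CH2 migrates, so the inserted C2' ends beside a ketone that can enolise in one direction only; this fixes the tetrasubstituted C1'=C2' bond and the coupling site at C1'.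
6. Stereochemistry: C5'/C6' from the oxazaborolidine-catalysed desymmetrisation; C3, C5a, C9a from two Shi epoxides (retention at C3 and C9a, inversion at C5a); C6 from the chair closure of the Z-dienol ether; C7 from equatorial methyl addition; E-alkene from metathesis.

Key step: step 10

Remark: the (S)-oxazaborolidine is assigned from the usual model with the quaternary carbon as the large group, and the D-fructose-derived ketone is taken to give (R)-configured epoxide carbons as for other trisubstituted olefins.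

**Route**

Step 1
Reactants: 1 geranyl bromide [(2E)-1-bromo-3,7-dimethylocta-2,6-diene]; 2 N-methoxy-N-methylacetamide
Product: 4 (4E)-N-methoxy-N,5,9-trimethyldeca-4,8-dienamide, via lithium enolate of the acetamide 3 (not isolated)
Conditions: LiN(iPr)2, THF, −78 °C; then 1, −78 → −30 °C
Reagents that add atoms: none
Why: The lithium enolate of the Weinreb acetamide should be C-alkylated by the primary allylic bromide (SN2 enolate alkylation), which keeps the E-trisubstituted double bond.

Step 2
Reactants: 4 (4E)-N-methoxy-N,5,9-trimethyldeca-4,8-dienamide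
Product: 5 (4R,5R,8R)-4,5:8,9-diepoxy-N-methoxy-N,5,9-trimethyldecanamide
Conditions: D-fructose-derived ketone catalyst (1,2:4,5-di-O-isopropylidene-β-D-erythro-2,3-hexodiulo-2,6-pyranose, 0.6 equiv), KHSO5 (Oxone), K2CO3, Bu4NHSO4, MeCN/CH2(OMe)2, aq. Na2B4O7 buffer (pH 10.5), 0 °C
Reagents that add atoms: potassium peroxymonosulfate, [K+].[O-]S(=O)(=O)OO
Why: Shi asymmetric epoxidation: the dioxirane should oxidise both trisubstituted olefins through a spiro transition state from the same face, setting the (R) carbinol carbon of the later oxepane (C3) and the trans (R,R) epoxide that later defines the ring fusion, while the amide is inert.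

Step 3
Reactants: 5 (4R,5R,8R)-4,5:8,9-diepoxy-N-methoxy-N,5,9-trimethyldecanamide
Product: 6 (7R,8R,11R)-7,8:11,12-diepoxy-8,12-dimethyltridec-1-en-4-one
Conditions: CH2=CHCH2MgBr (1.3 equiv), THF, −78 °C; aq. NH4Cl at −78 °C
Reagents that add atoms: allylmagnesium bromide, C=CC[Mg]Br
Why: Weinreb ketone synthesis: the Grignard reagent should add once (stable magnesium chelate), the trisubstituted epoxides are inert at −78 °C, and the cold neutral quench should keep the β,γ-double bond out of conjugation.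

Step 4
Reactants: 6 (7R,8R,11R)-7,8:11,12-diepoxy-8,12-dimethyltridec-1-en-4-one
Product: 8 tert-butyl{[(3Z,7R,8R,11R)-7,8:11,12-diepoxy-8,12-dimethyltrideca-1,3-dien-4-yl]oxy}dimethylsilane, via potassium dienolate 7 (not isolated)
Conditions: KN(SiMe3)2, THF, −78 °C; tBuMe2SiCl, −78 → 0 °C
Reagents that add atoms: tert-butyl(chloro)dimethylsilane, CC(C)(C)[Si](C)(C)Cl
Why: Deprotonation should occur at the doubly activated CH2 between the carbonyl and the vinyl group, and O-silylation of the extended potassium dienolate should give the regio-defined Z silyl dienol ether.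

Step 5
Reactants: 8 tert-butyl{[(3Z,7R,8R,11R)-7,8:11,12-diepoxy-8,12-dimethyltrideca-1,3-dien-4-yl]oxy}dimethylsilane
Product: 9 (3R,5aR,6R,9aR)-3-{[tert-butyl(dimethyl)silyl]oxy}-6-ethenyl-2,2,5a-trimethyloctahydro-1-benzoxepin-7(2H)-one
Conditions: tBuMe2SiOTf (0.3 equiv), 2,6-di-tert-butyl-4-methylpyridine, CH2Cl2, −78 → −40 °C; Et3N quench
Reagents that add atoms: none
Why: Silyl-triflate-promoted tandem oxa-/carbacyclisation of a 1,5-diepoxide terminated by an enol silane: silylation of the terminal epoxide should trigger attack of the second epoxide oxygen at the tertiary carbon (7-endo, C3 retained), and the epoxonium ion should be opened at its tertiary carbon with inversion by the α-carbon of the dienol ether through a chair (only the α-terminus can form the six-membered ring), which gives the trans fusion (C5a, C9a), places the vinyl group at C6 equatorial because it is trans to the chain on the Z-enol ether, and relays the silyl group from the enol oxygen to O3.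

Step 6
Reactants: 9 (3R,5aR,6R,9aR)-3-{[tert-butyl(dimethyl)silyl]oxy}-6-ethenyl-2,2,5a-trimethyloctahydro-1-benzoxepin-7(2H)-one
Product: 10 (3R,5aR,6R,7S,9aR)-3-{[tert-butyl(dimethyl)silyl]oxy}-6-ethenyl-2,2,5a,7-tetramethyldecahydro-1-benzoxepin-7-ol
Conditions: MeLi, CeCl3 (dried), THF, −78 °C
Reagents that add atoms: methyllithium, [Li]C
Why: 1,2-Addition of the weakly basic organocerium reagent should outrun enolisation of the β,γ-unsaturated ketone, and attack from the equatorial direction, away from the syn-axial methyl group on C5a, should give the axial (7S) tertiary alcohol.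

Step 7
Reactants: 11 2-methylcyclopentane-1,3-dione
Product: 12 2-methyl-2-(prop-2-en-1-yl)cyclopentane-1,3-dione
Conditions: allyl bromide, 1 M aq. NaOH, rt
Reagents that add atoms: allyl bromide, C=CCBr
Why: C-Alkylation of the stabilised enolate of the cyclic 1,3-dione with an allylic halide in aqueous base is a standard entry to 2,2-disubstituted cyclopentane-1,3-diones.

Step 8
Reactants: 12 2-methyl-2-(prop-2-en-1-yl)cyclopentane-1,3-dione
Product: 13 (2R,3R)-3-hydroxy-2-methyl-2-(prop-2-en-1-yl)cyclopentan-1-one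
Conditions: (S)-2-methyl-CBS-oxazaborolidine (20 mol %), BH3·SMe2 (0.6 equiv), THF, −30 °C
Reagents that add atoms: none
Why: Corey–Bakshi–Shibata reduction used as a desymmetrisation: with the quaternary carbon as the large group the (S)-catalyst should give the (R)-carbinol, and hydride delivery anti to the larger allyl group should place OH cis to allyl, so that C5' and C6' are both set here.

Step 9
Reactants: 13 (2R,3R)-3-hydroxy-2-methyl-2-(prop-2-en-1-yl)cyclopentan-1-one
Product: 14 (2R,3R)-3-{[tert-butyl(dimethyl)silyl]oxy}-2-methyl-2-(prop-2-en-1-yl)cyclopentan-1-one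
Conditions: tBuMe2SiOTf, 2,6-lutidine, CH2Cl2, −78 → 0 °C
Reagents that add atoms: tert-butyldimethylsilyl trifluoromethanesulfonate, CC(C)(C)[Si](C)(C)OS(=O)(=O)C(F)(F)F
Why: Silylation of the hindered secondary alcohol with a silyl triflate and a hindered base is standard and blocks retro-aldol cleavage and O-sulfonylation in the next steps.

Step 10
Reactants: 14 (2R,3R)-3-{[tert-butyl(dimethyl)silyl]oxy}-2-methyl-2-(prop-2-en-1-yl)cyclopentan-1-one
Product: 15 (2R,3R)-3-{[tert-butyl(dimethyl)silyl]oxy}-2,6-dimethyl-2-(prop-2-en-1-yl)cyclohexan-1-one (both C6 epimers)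
Conditions: CH3CHN2 (ca. 2 equiv, toluene solution), Sc(OTf)3 (10 mol %), toluene, −78 → −40 °C
Reagents that add atoms: diazoethane, CC=[N+]=[N-]
Why: Sc(OTf)3 activates the ketone, the carbon of diazoethane adds to the carbonyl carbon to give a β-oxido alkanediazonium species, and a ring bond migrates from the carbonyl carbon to the diazo carbon with loss of N2, so that a CH–CH3 unit is inserted into the five-membered ring. The closest known reaction type is the Lewis-acid-catalysed homologation of cycloalkanones with non-stabilised diazoalkanes (Tiffeneau–Demjanov-type ring expansion). No ring is closed by cyclisation: the cyclohexanone arises from the cyclopentanone by a 1,2-shift of the ring CH2 (future C3') that enlarges the ring by one atom (C2'). The new stereocentre C2' forms as a mixture of epimers, which does not matter because it becomes sp2 in step 11, and C5' and C6' are untouched because neither is the migrating carbon. The step needs migration of the CH2 and not of the quaternary C6', and a single homologation: the fully substituted, inductively deactivated (β-silyloxy) carbon is the poorer and more hindered migrating group, and the product ketone, now flanked by a quaternary and a tertiary carbon, is far less reactive towards diazoethane than 14.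

Step 11
Reactants: 15 (2R,3R)-3-{[tert-butyl(dimethyl)silyl]oxy}-2,6-dimethyl-2-(prop-2-en-1-yl)cyclohexan-1-one
Product: 17 (5R,6R)-5-{[tert-butyl(dimethyl)silyl]oxy}-2,6-dimethyl-6-(prop-2-en-1-yl)cyclohex-1-en-1-yl trifluoromethanesulfonate, via potassium enolate 16 (not isolated)
Conditions: KN(SiMe3)2, THF, −78 → 0 °C; PhNTf2, −78 °C → rt
Reagents that add atoms: N-phenylbis(trifluoromethanesulfonimide), O=S(=O)(N(c1ccccc1)S(=O)(=O)C(F)(F)F)C(F)(F)F
Why: Only C2' carries an α-hydrogen, so deprotonation and O-sulfonylation should give a single, tetrasubstituted enol triflate (regiospecific enol triflate formation) and erase the epimers.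

Step 12
Reactants: 17 (5R,6R)-5-{[tert-butyl(dimethyl)silyl]oxy}-2,6-dimethyl-6-(prop-2-en-1-yl)cyclohex-1-en-1-yl trifluoromethanesulfonate
Product: 18 (5R,6R)-5-{[tert-butyl(dimethyl)silyl]oxy}-6-[(2E)-4-hydroxy-4-methylpent-2-en-1-yl]-2,6-dimethylcyclohex-1-en-1-yl trifluoromethanesulfonate
Conditions: 2-methylbut-3-en-2-ol (5 equiv), second-generation Grubbs catalyst (5 mol %), CH2Cl2, 40 °C
Reagents that add atoms: 2-methylbut-3-en-2-ol, CC(C)(O)C=C
Why: Olefin cross-metathesis of the terminal allyl group with an excess of the tertiary allylic alcohol, which does not homodimerise, should give the E-disubstituted alkene, while the tetrasubstituted enol triflate alkene stays out of the reaction.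

Step 13
Reactants: 10 (3R,5aR,6R,7S,9aR)-3-{[tert-butyl(dimethyl)silyl]oxy}-6-ethenyl-2,2,5a,7-tetramethyldecahydro-1-benzoxepin-7-ol; 18 (5R,6R)-5-{[tert-butyl(dimethyl)silyl]oxy}-6-[(2E)-4-hydroxy-4-methylpent-2-en-1-yl]-2,6-dimethylcyclohex-1-en-1-yl trifluoromethanesulfonate
Product: 20 3,5'-bis-O-[tert-butyl(dimethyl)silyl] derivative of the target, via B-alkyl-9-borabicyclo[3.3.1]nonane 19 (not isolated)
Conditions: 9-borabicyclo[3.3.1]nonane dimer (2.2 equiv B–H), THF, rt; then aq. Cs2CO3, 18, PdCl2(dppf) (10 mol %), AsPh3, DMF, 50 °C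
Reagents that add atoms: none
Why: Anti-Markovnikov hydroboration of the vinyl group followed by B-alkyl Suzuki–Miyaura coupling with the enol triflate (zerovalent palladium formed in situ, AsPh3 to speed transmetalation) should join the halves at the fully substituted alkene carbon C1' without moving the double bond, and free tertiary hydroxyl groups are tolerated.

Step 14
Reactants: 20 3,5'-bis-O-[tert-butyl(dimethyl)silyl] derivative of the target
Product: 21 target
Conditions: Bu4NF, THF, 50 °C
Reagents that add atoms: none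
Why: Fluoride should cleave both secondary silyl ethers (Si–F bond formation), and the tertiary and allylic alcohols are stable to these basic conditions.

**Compound list**

1 | geranyl bromide, (2E)-1-bromo-3,7-dimethylocta-2,6-diene | CC(C)=CCC/C(C)=C/CBr | starting material
2 | N-methoxy-N-methylacetamide | CC(=O)N(C)OC | starting material
3 | lithium enolate of N-methoxy-N-methylacetamide | C=C(O[Li])N(C)OC | intermediate
4 | (4E)-N-methoxy-N,5,9-trimethyldeca-4,8-dienamide | CC(C)=CCC/C(C)=C/CCC(=O)N(C)OC | intermediate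
5 | (4R,5R,8R)-4,5:8,9-diepoxy-N-methoxy-N,5,9-trimethyldecanamide | CC1(C)O[C@@H]1CC[C@@]2(C)O[C@@H]2CCC(=O)N(C)OC | intermediate
6 | (7R,8R,11R)-7,8:11,12-diepoxy-8,12-dimethyltridec-1-en-4-one | CC1(C)O[C@@H]1CC[C@@]2(C)O[C@@H]2CCC(=O)CC=C | intermediate
7 | potassium (3Z)-dienolate of 6 | CC1(C)O[C@@H]1CC[C@@]2(C)O[C@@H]2CC/C(O[K])=C/C=C | intermediate
8 | tert-butyl{[(3Z,7R,8R,11R)-7,8:11,12-diepoxy-8,12-dimethyltrideca-1,3-dien-4-yl]oxy}dimethylsilane | CC1(C)O[C@@H]1CC[C@@]2(C)O[C@@H]2CC/C(O[Si](C)(C)C(C)(C)C)=C/C=C | intermediate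
9 | (3R,5aR,6R,9aR)-3-{[tert-butyl(dimethyl)silyl]oxy}-6-ethenyl-2,2,5a-trimethyloctahydro-1-benzoxepin-7(2H)-one (trans-fused oxepane–cyclohexanone) | C=C[C@@H]1[C@@]2(C)CC[C@@H](O[Si](C)(C)C(C)(C)C)C(C)(C)O[C@@H]2CCC1=O | intermediate
10 | (3R,5aR,6R,7S,9aR)-3-{[tert-butyl(dimethyl)silyl]oxy}-6-ethenyl-2,2,5a,7-tetramethyldecahydro-1-benzoxepin-7-ol | C=C[C@@H]1[C@@]2(C)CC[C@@H](O[Si](C)(C)C(C)(C)C)C(C)(C)O[C@@H]2CC[C@]1(C)O | intermediate
11 | 2-methylcyclopentane-1,3-dione | CC1C(=O)CCC1=O | starting material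
12 | 2-methyl-2-(prop-2-en-1-yl)cyclopentane-1,3-dione | C=CCC1(C)C(=O)CCC1=O | intermediate
13 | (2R,3R)-3-hydroxy-2-methyl-2-(prop-2-en-1-yl)cyclopentan-1-one (OH cis to allyl) | C=CC[C@]1(C)[C@H](O)CCC1=O | intermediate
14 | (2R,3R)-3-{[tert-butyl(dimethyl)silyl]oxy}-2-methyl-2-(prop-2-en-1-yl)cyclopentan-1-one | C=CC[C@]1(C)[C@H](O[Si](C)(C)C(C)(C)C)CCC1=O | intermediate
15 | (2R,3R)-3-{[tert-butyl(dimethyl)silyl]oxy}-2,6-dimethyl-2-(prop-2-en-1-yl)cyclohexan-1-one (both C6 epimers) | C=CC[C@]1(C)[C@H](O[Si](C)(C)C(C)(C)C)CCC(C)C1=O | intermediate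
16 | potassium enolate of 15 | C=CC[C@]1(C)[C@H](O[Si](C)(C)C(C)(C)C)CCC(C)=C1O[K] | intermediate
17 | (5R,6R)-5-{[tert-butyl(dimethyl)silyl]oxy}-2,6-dimethyl-6-(prop-2-en-1-yl)cyclohex-1-en-1-yl trifluoromethanesulfonate | C=CC[C@]1(C)[C@H](O[Si](C)(C)C(C)(C)C)CCC(C)=C1OS(=O)(=O)C(F)(F)F | intermediate
18 | (5R,6R)-5-{[tert-butyl(dimethyl)silyl]oxy}-6-[(2E)-4-hydroxy-4-methylpent-2-en-1-yl]-2,6-dimethylcyclohex-1-en-1-yl trifluoromethanesulfonate | CC(C)(O)/C=C/C[C@]1(C)[C@H](O[Si](C)(C)C(C)(C)C)CCC(C)=C1OS(=O)(=O)C(F)(F)F | intermediate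
19 | 9-{2-[(3R,5aR,6R,7S,9aR)-3-{[tert-butyl(dimethyl)silyl]oxy}-7-hydroxy-2,2,5a,7-tetramethyldecahydro-1-benzoxepin-6-yl]ethyl}-9-borabicyclo[3.3.1]nonane | C(C[C@@H]1[C@@]2(C)CC[C@@H](O[Si](C)(C)C(C)(C)C)C(C)(C)O[C@@H]2CC[C@]1(C)O)B3C4CCCC3CCC4 | intermediate
20 | 3,5'-bis-O-[tert-butyl(dimethyl)silyl] derivative of the target (silyl ethers at the oxepane carbinol and at the cyclohexene carbinol) | CC1=C(CC[C@@H]2[C@@]3(C)CC[C@@H](O[Si](C)(C)C(C)(C)C)C(C)(C)O[C@@H]3CC[C@]2(C)O)[C@](C)(C/C=C/C(C)(C)O)[C@H](O[Si](C)(C)C(C)(C)C)CC1 | intermediate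
21 | target | CC1=C(CC[C@@H]2[C@@]3(C)CC[C@@H](O)C(C)(C)O[C@@H]3CC[C@]2(C)O)[C@](C)(C/C=C/C(C)(C)O)[C@H](O)CC1 | target

**Summary**

Total step count: 14. Longest linear sequence: 8 steps (steps 1–6, 13, 14; the sequence 7–12, 13, 14 is equally long).

Steps most likely to fail:

Step 5. The tandem closure may be diverted by opening of the epoxonium ion at its secondary carbon, by alkylation through the γ-terminus of the dienol ether, or by migration of the β,γ-double bond of the product into conjugation. The fallback moves the silicon of the terminator from oxygen to carbon and carries C7 as a carbinol. It sets out from Weinreb amide 5. With (E)-3-(trimethylsilyl)prop-1-en-1-yllithium (from (E)-(3-iodoprop-2-en-1-yl)trimethylsilane and tBuLi, THF, −78 °C), 5 should give the γ-silyl enone (2E,7R,8R,11R)-7,8:11,12-diepoxy-8,12-dimethyl-1-(trimethylsilyl)tridec-2-en-4-one F1. Luche reduction (NaBH4, CeCl3, MeOH, −40 °C) should give the allylic alcohol (2E,7R,8R,11R)-7,8:11,12-diepoxy-8,12-dimethyl-1-(trimethylsilyl)tridec-2-en-4-ol F2 (C4 epimers, of no consequence), and acetylation (Ac2O, pyridine, DMAP) the acetate (2E,7R,8R,11R)-7,8:11,12-diepoxy-8,12-dimethyl-1-(trimethylsilyl)tridec-2-en-4-yl acetate F3. With tBuMe2SiOTf (1.1 equiv) and 2,6-di-tert-butyl-4-methylpyridine at −78 °C the same epoxonium cascade should then be ended by the allylsilane (Hosomi–Sakurai-type closure with loss of Me3Si, vinyl group formed at C6) to give (3R,5aR,6R,9aR)-3-{[tert-butyl(dimethyl)silyl]oxy}-6-ethenyl-2,2,5a-trimethyldecahydro-1-benzoxepin-7-yl acetate F4. Methanolysis (K2CO3, MeOH) to (3R,5aR,6R,9aR)-3-{[tert-butyl(dimethyl)silyl]oxy}-6-ethenyl-2,2,5a-trimethyldecahydro-1-benzoxepin-7-ol F5 and Dess–Martin oxidation come back to the route at ketone 9.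

Step 10. Addition of diazoethane to the neopentyl-type carbonyl group may be slow, so that epoxide formation or migration of the wrong ring bond competes. The fallback brings in the ring carbon and its methyl group separately and sets out from 14. Me3SiCHN2 with BF3·OEt2 (CH2Cl2, −78 °C) should insert a CH(SiMe3) unit to give (2R,3R)-3-{[tert-butyl(dimethyl)silyl]oxy}-2-methyl-2-(prop-2-en-1-yl)-6-(trimethylsilyl)cyclohexan-1-one F6, whose C-silyl group blocks a second insertion. K2CO3 in MeOH should cleave the C–Si bond to (2R,3R)-3-{[tert-butyl(dimethyl)silyl]oxy}-2-methyl-2-(prop-2-en-1-yl)cyclohexan-1-one F7. Methylation at the only enolisable position (LiN(iPr)2, MeI, THF, −78 °C) comes back to the route at 15.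

Step 13. Transmetalation to the hindered, fully substituted alkenylpalladium triflate may be slow, so that triflate hydrolysis and protodeboronation win. The fallback changes the nucleophile from boron to zinc and sets out from 10. Hydroboration–oxidation (9-borabicyclo[3.3.1]nonane, then NaOH, H2O2) through borane 19 should give (3R,5aR,6R,7S,9aR)-3-{[tert-butyl(dimethyl)silyl]oxy}-6-(2-hydroxyethyl)-2,2,5a,7-tetramethyldecahydro-1-benzoxepin-7-ol F8. I2, PPh3 and imidazole should give the primary iodide (3R,5aR,6R,7S,9aR)-3-{[tert-butyl(dimethyl)silyl]oxy}-6-(2-iodoethyl)-2,2,5a,7-tetramethyldecahydro-1-benzoxepin-7-ol F9. Zinc insertion (Zn dust, LiCl, THF) should give the alkylzinc iodide {2-[(3R,5aR,6R,7S,9aR)-3-{[tert-butyl(dimethyl)silyl]oxy}-7-hydroxy-2,2,5a,7-tetramethyldecahydro-1-benzoxepin-6-yl]ethyl}(iodo)zinc F10. Negishi coupling with triflate 18 (Pd(OAc)2, SPhos, THF, 50 °C) comes back to the route at 20.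

**Further compounds**

F1 | step 5 | (2E,7R,8R,11R)-7,8:11,12-diepoxy-8,12-dimethyl-1-(trimethylsilyl)tridec-2-en-4-one | CC1(C)O[C@@H]1CC[C@@]2(C)O[C@@H]2CCC(=O)/C=C/C[Si](C)(C)C
F2 | step 5 | (2E,7R,8R,11R)-7,8:11,12-diepoxy-8,12-dimethyl-1-(trimethylsilyl)tridec-2-en-4-ol (C4 epimers) | CC1(C)O[C@@H]1CC[C@@]2(C)O[C@@H]2CCC(O)/C=C/C[Si](C)(C)C
F3 | step 5 | (2E,7R,8R,11R)-7,8:11,12-diepoxy-8,12-dimethyl-1-(trimethylsilyl)tridec-2-en-4-yl acetate (C4 epimers) | CC1(C)O[C@@H]1CC[C@@]2(C)O[C@@H]2CCC(OC(C)=O)/C=C/C[Si](C)(C)C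
F4 | step 5 | (3R,5aR,6R,9aR)-3-{[tert-butyl(dimethyl)silyl]oxy}-6-ethenyl-2,2,5a-trimethyldecahydro-1-benzoxepin-7-yl acetate (C7 epimers) | C=C[C@@H]1[C@@]2(C)CC[C@@H](O[Si](C)(C)C(C)(C)C)C(C)(C)O[C@@H]2CCC1OC(C)=O
F5 | step 5 | (3R,5aR,6R,9aR)-3-{[tert-butyl(dimethyl)silyl]oxy}-6-ethenyl-2,2,5a-trimethyldecahydro-1-benzoxepin-7-ol (C7 epimers) | C=C[C@@H]1[C@@]2(C)CC[C@@H](O[Si](C)(C)C(C)(C)C)C(C)(C)O[C@@H]2CCC1O
F6 | step 10 | (2R,3R)-3-{[tert-butyl(dimethyl)silyl]oxy}-2-methyl-2-(prop-2-en-1-yl)-6-(trimethylsilyl)cyclohexan-1-one (C6 epimers) | C=CC[C@]1(C)[C@H](O[Si](C)(C)C(C)(C)C)CCC([Si](C)(C)C)C1=O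
F7 | step 10 | (2R,3R)-3-{[tert-butyl(dimethyl)silyl]oxy}-2-methyl-2-(prop-2-en-1-yl)cyclohexan-1-one | C=CC[C@]1(C)[C@H](O[Si](C)(C)C(C)(C)C)CCCC1=O
F8 | step 13 | (3R,5aR,6R,7S,9aR)-3-{[tert-butyl(dimethyl)silyl]oxy}-6-(2-hydroxyethyl)-2,2,5a,7-tetramethyldecahydro-1-benzoxepin-7-ol | OCC[C@@H]1[C@@]2(C)CC[C@@H](O[Si](C)(C)C(C)(C)C)C(C)(C)O[C@@H]2CC[C@]1(C)O
F9 | step 13 | (3R,5aR,6R,7S,9aR)-3-{[tert-butyl(dimethyl)silyl]oxy}-6-(2-iodoethyl)-2,2,5a,7-tetramethyldecahydro-1-benzoxepin-7-ol | ICC[C@@H]1[C@@]2(C)CC[C@@H](O[Si](C)(C)C(C)(C)C)C(C)(C)O[C@@H]2CC[C@]1(C)O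
F10 | step 13 | {2-[(3R,5aR,6R,7S,9aR)-3-{[tert-butyl(dimethyl)silyl]oxy}-7-hydroxy-2,2,5a,7-tetramethyldecahydro-1-benzoxepin-6-yl]ethyl}(iodo)zinc | I[Zn]CC[C@@H]1[C@@]2(C)CC[C@@H](O[Si](C)(C)C(C)(C)C)C(C)(C)O[C@@H]2CC[C@]1(C)O
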